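**Plan**

- Ring atoms are numbered O1–O2–C3–C4=C5–C6, and the 1,2-dioxine is the only ring. C3 carries OMe and the C16 chain and is a ketone held as a cyclic methyl perketal. It lies between the first chain carbon C1' and the Z-alkene carbon C4, so this one carbon can enter as carbon monoxide.
- Cuts: first C3–OMe and O2–C3, which opens the ring to a γ-peroxy Z-enone. Then C3–C4 and C3–C1' together, giving a Z-alkenyl iodide, CO and hexadecylzinc iodide. Then the Z-alkene back to an iodoalkyne, C6–O1 back to an enynal, and the enal C=C back to a Wittig pair.
- Forward: the five-carbon peroxy iodide is built linearly. One carbonylative coupling joins chain, carbonyl and alkene. The ring closes last, when the freed hydroperoxide adds to the C3 ketone and OH is exchanged for OMe.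
- Stereochemistry: C6 (R) comes from the amine catalyst of the conjugate peroxidation. The Z-alkene comes from syn hydrogen delivery by diimide. C3 (S) comes from acid methanolysis of the ring hemiperketal, which is expected to give both C3 configurations; chondrillin is separated and the epimeric fraction re-equilibrated.

Key step: step 9

Remark: the facial sense of step 3 is assigned from the usual steric-shielding model of diarylprolinol silyl ethers (attack anti to the CAr2OSi group on the s-trans E-iminium ion); the absolute configuration would be confirmed at the methyl ester stage before going on.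

**Route**

Step 1
Reactants: 1 3-(trimethylsilyl)prop-2-ynal; 2 (triphenylphosphoranylidene)acetaldehyde
Product: 3 (2E)-5-(trimethylsilyl)pent-2-en-4-ynal
Conditions: 2 (1.05 equiv), PhMe, rt
Reagents that add atoms: none
Why: Wittig olefination with a stabilised formyl ylide gives the E-enal, and a second homologation should not compete because the ynal is much more electrophilic than the conjugated enynal that forms.

Step 2
Reactants: 4 2,3-dimethylbut-2-ene
Product: 7 2-methoxypropan-2-yl hydroperoxide, via primary ozonide 5 (not isolated), via acetone O-oxide 6 (not isolated)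
Conditions: O3, CH2Cl2/MeOH, −78 °C; N2 purge; kept cold and used as a titrated solution
Reagents that add atoms: ozone, [O-][O+]=O; methanol, CO
Why: Criegee ozonolysis of a tetrasubstituted alkene in methanol, in which the primary ozonide 5 splits into acetone and the carbonyl oxide 6 and methanol traps 6 as the hydroperoxy ketal, is the standard preparation of this reagent.

Step 3
Reactants: 3 (2E)-5-(trimethylsilyl)pent-2-en-4-ynal; 7 2-methoxypropan-2-yl hydroperoxide
Product: 8 (3R)-3-[(2-methoxypropan-2-yl)peroxy]-5-(trimethylsilyl)pent-4-ynal
Conditions: (R)-2-[diphenyl(trimethylsilyloxy)methyl]pyrrolidine (10 mol %), 7 (1.5 equiv), PhMe, 0 °C; short silica plug, used at once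
Reagents that add atoms: none
Why: Iminium-catalysed conjugate addition of a hydroperoxide to an enal (organocatalytic β-peroxidation): in the s-trans E-iminium ion of 3 the CPh2(OSiMe3) group of the (R)-catalyst blocks one face, so the peroxy oxygen reaches C3 from the open face and sets the 3R centre (ring C6 of the target), while the silyl cap on the alkyne disfavours 1,6-addition and the bulky tertiary hydroperoxide disfavours closure of the enamine to an epoxide.

Step 4
Reactants: 8 (3R)-3-[(2-methoxypropan-2-yl)peroxy]-5-(trimethylsilyl)pent-4-ynal
Product: 9 (3R)-3-[(2-methoxypropan-2-yl)peroxy]-5-(trimethylsilyl)pent-4-ynoic acid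
Conditions: NaClO2, NaH2PO4, 2-methylbut-2-ene, t-BuOH/H2O, 0 °C
Reagents that add atoms: sodium chlorite, [Na+].[O-]Cl=O
Why: Pinnick oxidation converts the aldehyde into the acid in a phosphate buffer without base, so the β-peroxy carbonyl compound cannot lose the peroxide by E1cB elimination, and chlorite should leave the O–O bond, the alkynylsilane and, at 0 °C with short exposure, the perketal intact.

Step 5
Reactants: 9 (3R)-3-[(2-methoxypropan-2-yl)peroxy]-5-(trimethylsilyl)pent-4-ynoic acid
Product: 10 methyl (3R)-3-[(2-methoxypropan-2-yl)peroxy]-5-(trimethylsilyl)pent-4-ynoate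
Conditions: Me3SiCHN2, PhMe/MeOH, 0 °C
Reagents that add atoms: (trimethylsilyl)diazomethane, C[Si](C)(C)C=[N+]=[N-]
Why: O-Methylation of a carboxylic acid with trimethylsilyldiazomethane in methanol is fast and neutral, so the stereocentre, the perketal and the alkynylsilane should be unaffected.

Step 6
Reactants: 10 methyl (3R)-3-[(2-methoxypropan-2-yl)peroxy]-5-(trimethylsilyl)pent-4-ynoate
Product: 11 methyl (3R)-5-iodo-3-[(2-methoxypropan-2-yl)peroxy]pent-4-ynoate
Conditions: N-iodosuccinimide, AgNO3 (10 mol %), DMF, rt, dark
Reagents that add atoms: N-iodosuccinimide, O=C1CCC(=O)N1I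
Why: Silver-catalysed iododesilylation of an alkynylsilane with N-iodosuccinimide, running through a silver acetylide, gives the 1-iodoalkyne in one neutral operation and avoids a basic desilylation that could trigger Kornblum–DeLaMare cleavage at the propargylic C–H.

Step 7
Reactants: 11 methyl (3R)-5-iodo-3-[(2-methoxypropan-2-yl)peroxy]pent-4-ynoate
Product: 12 methyl (3R,4Z)-5-iodo-3-[(2-methoxypropan-2-yl)peroxy]pent-4-enoate
Conditions: 2-nitrobenzenesulfonylhydrazide, Et3N, THF/i-PrOH, rt
Reagents that add atoms: none
Why: Diimide released from the sulfonylhydrazide transfers two hydrogens to one face of the iodoalkyne in a concerted syn reduction and so gives the Z-iodoalkene, it does not reduce O–O bonds, the iodoalkyne should be consumed faster than the iodoalkene formed, and triethylamine neutralises the sulfinic acid that could otherwise cleave the perketal.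

Step 8
Reactants: 13 1-iodohexadecane
Product: 14 hexadecylzinc iodide
Conditions: Zn dust (activated with BrCH2CH2Br and Me3SiCl), THF, 40 °C; titrated THF solution
Reagents that add atoms: zinc, [Zn]
Why: Oxidative insertion of activated zinc into a primary alkyl iodide gives the alkylzinc iodide, a nucleophile mild enough to tolerate esters, enones and peroxides.

Step 9
Reactants: 12 methyl (3R,4Z)-5-iodo-3-[(2-methoxypropan-2-yl)peroxy]pent-4-enoate; 14 hexadecylzinc iodide; 15 carbon monoxide
Product: 16 methyl (3R,4Z)-3-[(2-methoxypropan-2-yl)peroxy]-6-oxodocos-4-enoate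
Conditions: Pd(PPh3)4 (5 mol %), CO (1 atm), THF/DMA, rt, dark; 14 (1.5 equiv) added slowly
Reagents that add atoms: none
Why: Pd(PPh3)4 supplies zerovalent palladium, which enters the C–I bond of 12 without changing the alkene geometry; the Z-alkenylpalladium iodide takes up CO to become a Z-enoylpalladium iodide, the hexadecyl group of 14 is handed from zinc to palladium, and C–C reductive elimination gives ketone 16, so that C3–C4 and C3–C1' (ring numbering of the target) are both made here. The closest known reaction type is the three-component ketone synthesis from alkylzinc iodides, CO at one atmosphere and alkenyl or aryl iodides under Pd(PPh3)4, and palladium cross-couplings are also known on alkenyl halides that carry dialkyl peroxides or perketals. No ring is closed in this step, the dioxine ring being formed only in step 10, and no stereocentre is created. Two selectivities are needed: CO insertion must precede transmetalation, which the CO atmosphere, the sluggish transmetalation of an alkylzinc iodide and its slow addition should secure, and the Z geometry must persist, which room temperature, exclusion of light and the absence of base should secure. The preset centre at ring C6 is not at risk because the perketal offers no O–H to the organozinc and the medium is neutral, and the alkylzinc iodide is too weak a nucleophile to attack the ester or the enone.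

Step 10
Reactants: 16 methyl (3R,4Z)-3-[(2-methoxypropan-2-yl)peroxy]-6-oxodocos-4-enoate
Product: 19 chondrillin [methyl 2-[(3S,6R)-3-hexadecyl-3-methoxy-3,6-dihydro-1,2-dioxin-6-yl]acetate], via hydroperoxy Z-enone 17 (not isolated), via ring hemiperketal 18 (not isolated)
Conditions: TsOH·H2O (10 mol %), MeOH, 0 °C to rt; NaHCO3; chromatography
Reagents that add atoms: methanol, CO
Why: Acid-catalysed ketal exchange with methanol removes the 2-methoxypropan-2-yl group as 2,2-dimethoxypropane, the freed hydroperoxide 17 adds through its terminal oxygen to the Z-enone carbonyl (6-exo-trig) to give the ring hemiperketal 18, and ionisation of 18 to the ring peroxycarbenium ion followed by capture of methanol gives the methyl perketal; both configurations at C3 are expected, chondrillin is separated by chromatography and the epimeric fraction is returned to the same acidic methanol, in which the two interconvert through that cation, while C6 is not touched.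

**Compound list**

1 | 3-(trimethylsilyl)prop-2-ynal | C[Si](C)(C)C#CC=O | starting material
2 | (triphenylphosphoranylidene)acetaldehyde | O=CC=P(c1ccccc1)(c1ccccc1)c1ccccc1 | starting material
3 | (2E)-5-(trimethylsilyl)pent-2-en-4-ynal | C[Si](C)(C)C#C/C=C/C=O | intermediate
4 | 2,3-dimethylbut-2-ene | CC(C)=C(C)C | starting material
5 | 4,4,5,5-tetramethyl-1,2,3-trioxolane (primary ozonide) | CC1(C)OOOC1(C)C | intermediate
6 | acetone O-oxide (carbonyl oxide) | CC(C)=[O+][O-] | intermediate
7 | 2-methoxypropan-2-yl hydroperoxide | COC(C)(C)OO | intermediate
8 | (3R)-3-[(2-methoxypropan-2-yl)peroxy]-5-(trimethylsilyl)pent-4-ynal | COC(C)(C)OO[C@@H](C#C[Si](C)(C)C)CC=O | intermediate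
9 | (3R)-3-[(2-methoxypropan-2-yl)peroxy]-5-(trimethylsilyl)pent-4-ynoic acid | COC(C)(C)OO[C@@H](C#C[Si](C)(C)C)CC(=O)O | intermediate
10 | methyl (3R)-3-[(2-methoxypropan-2-yl)peroxy]-5-(trimethylsilyl)pent-4-ynoate | COC(C)(C)OO[C@@H](C#C[Si](C)(C)C)CC(=O)OC | intermediate
11 | methyl (3R)-5-iodo-3-[(2-methoxypropan-2-yl)peroxy]pent-4-ynoate | COC(C)(C)OO[C@@H](C#CI)CC(=O)OC | intermediate
12 | methyl (3R,4Z)-5-iodo-3-[(2-methoxypropan-2-yl)peroxy]pent-4-enoate | COC(C)(C)OO[C@@H](/C=C\I)CC(=O)OC | intermediate
13 | 1-iodohexadecane | CCCCCCCCCCCCCCCCI | starting material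
14 | hexadecylzinc iodide | CCCCCCCCCCCCCCCC[Zn]I | intermediate
15 | carbon monoxide | [C-]#[O+] | starting material
16 | methyl (3R,4Z)-3-[(2-methoxypropan-2-yl)peroxy]-6-oxodocos-4-enoate | CCCCCCCCCCCCCCCCC(=O)/C=C\[C@@H](CC(=O)OC)OOC(C)(C)OC | intermediate
17 | methyl (3R,4Z)-3-hydroperoxy-6-oxodocos-4-enoate | CCCCCCCCCCCCCCCCC(=O)/C=C\[C@@H](CC(=O)OC)OO | intermediate
18 | methyl 2-[(6R)-3-hexadecyl-3-hydroxy-3,6-dihydro-1,2-dioxin-6-yl]acetate (both C3 anomers) | CCCCCCCCCCCCCCCCC1(O)C=C[C@@H](CC(=O)OC)OO1 | intermediate
19 | chondrillin, methyl 2-[(3S,6R)-3-hexadecyl-3-methoxy-3,6-dihydro-1,2-dioxin-6-yl]acetate (OMe trans to the C6 side chain) | CCCCCCCCCCCCCCCC[C@@]1(OC)C=C[C@@H](CC(=O)OC)OO1 | target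

**Step count**

Total: 10 steps. Longest linear sequence: 8 steps (steps 1, 3, 4, 5, 6, 7, 9 and 10, counted from 1); steps 2 and 8 are one-step side branches.

**Steps most likely to fail**

Step 9 (carbonylative coupling). Direct alkyl–alkenyl coupling may outrun CO insertion, the Z-enone may isomerise to E through reversible phosphine addition, or the O–O bond may be cleaved reductively by zerovalent palladium in the presence of the organozinc. The fallback sets out from 12 and comes back at 16. Iodide 12 would be stannylated with (Me3Sn)2 and Pd(PPh3)4 (PhMe, 50 °C) to methyl (3R,4Z)-3-[(2-methoxypropan-2-yl)peroxy]-5-(trimethylstannyl)pent-4-enoate F1. F1 would then be acylated with commercial heptadecanoyl chloride in a Stille coupling (Pd2(dba)3, tri(2-furyl)phosphine, THF, rt) to give 16. The acyl carbon then arrives already bonded to the chain, so the outcome no longer depends on the relative rates of CO insertion and transmetalation, and no organozinc is present.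

Step 3 (asymmetric peroxidation). Facial discrimination on the slim enynal may be insufficient, the enamine may close to an epoxide with loss of the peroxide, or the oxa-Michael addition may reverse during isolation. The fallback sets out from 1 and comes back at 8. Aldehyde 1 would undergo asymmetric allylboration with the enantiomer of B-allyldiisopinocampheylborane that delivers the (S)-carbinol (expected to be the reagent derived from (+)-α-pinene; Et2O, −78 °C), giving (3S)-1-(trimethylsilyl)hex-5-en-1-yn-3-ol F2. MsCl and Et3N (CH2Cl2, −20 °C) would convert it into (3S)-1-(trimethylsilyl)hex-5-en-1-yn-3-yl methanesulfonate F3. SN2 displacement with the caesium salt of 7 (CsOH, DMF, 0 °C) would proceed with inversion to (4R)-4-[(2-methoxypropan-2-yl)peroxy]-6-(trimethylsilyl)hex-1-en-5-yne F4. Selective ozonolysis of the terminal alkene (O3, CH2Cl2, −78 °C; Me2S) would then give aldehyde 8. The stereocentre would thus come from a reagent-controlled carbonyl addition and a stereospecific substitution instead of a catalytic conjugate addition.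

Step 7 (diimide reduction). The Z-iodoalkene may be reduced further to the saturated iodide, or the amine may induce Kornblum–DeLaMare fragmentation at the propargylic C–H. The fallback sets out from 11 and comes back at 12. Hydroboration of 11 with dicyclohexylborane (THF, 0 °C) adds H and B syn, with boron on the iodine-bearing carbon, to give methyl (3R,4Z)-5-(dicyclohexylboranyl)-5-iodo-3-[(2-methoxypropan-2-yl)peroxy]pent-4-enoate F5. Protonolysis of the C–B bond with AcOH (0 °C, brief) proceeds with retention and gives 12. The hindered borane cannot add a second time and no amine is used.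

**Further compounds**

F1 | step 9 | methyl (3R,4Z)-3-[(2-methoxypropan-2-yl)peroxy]-5-(trimethylstannyl)pent-4-enoate | COC(C)(C)OO[C@@H](/C=C\[Sn](C)(C)C)CC(=O)OC
F2 | step 3 | (3S)-1-(trimethylsilyl)hex-5-en-1-yn-3-ol | O[C@H](C#C[Si](C)(C)C)CC=C
F3 | step 3 | (3S)-1-(trimethylsilyl)hex-5-en-1-yn-3-yl methanesulfonate | CS(=O)(=O)O[C@H](C#C[Si](C)(C)C)CC=C
F4 | step 3 | (4R)-4-[(2-methoxypropan-2-yl)peroxy]-6-(trimethylsilyl)hex-1-en-5-yne | COC(C)(C)OO[C@@H](C#C[Si](C)(C)C)CC=C
F5 | step 7 | methyl (3R,4Z)-5-(dicyclohexylboranyl)-5-iodo-3-[(2-methoxypropan-2-yl)peroxy]pent-4-enoate | COC(C)(C)OO[C@@H](/C=C(\I)B(C1CCCCC1)C1CCCCC1)CC(=O)OC
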